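## Structural features

The target is one γ-butyrolactone ring (O1, C2 as the carbonyl, C3, C4, C5) carrying an exocyclic methylene on C3, a carboxylic acid on C4 and, on C5, an unbranched 14-oxopentadecyl chain of thirteen methylenes followed by a methyl ketone. C4 and C5 are the only stereocentres; they are neighbours, both S, and hold the acid and the chain cis, the less stable arrangement for such 4,5-disubstituted lactones. The hydrogen on C4 is α to the acid and allylic to the conjugated methylene, so base can epimerise C4 to the trans series or pull the double bond into the ring. The methylene lactone is also a Michael acceptor, and the remote ketone must be masked whenever an organometallic reagent is used. The chain poses a carbon-counting problem and no selectivity problem. The real difficulty is to set C4 relative to C5 in the cis sense and to bring in the methylene without a late, base-mediated methylenation beside the epimerisable centre. The key step exploits the fact that the carboxyl carbon on C4 stands 1,3 to the oxygen on C5 (O1–C5–C4–C) while C3, next to C4, bears the methylene. A one-carbon radical anchored through silicon on the C5 oxygen can therefore reach C4 and nothing else, and a radical leaving group on the C3 methyl carbon of a C3=C4 alkene turns the addition into an allylic transposition that leaves C3=CH2.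

## Logic of the disconnections

**25 ⇒ 22.** The O1–C2 lactone bond is opened and the ketone is masked. In 22 the C2 carboxyl is a tert-butyl ester, C4 carries the free acid, C5 a free hydroxyl and the ketone is a dioxolane. Once C4 bears CO2H, the C5 hydroxyl is the only group that can close a five-membered ring (attack on the C4 carboxyl would give a four-membered one), so ring closure needs no selectivity. The gain is that ring strain and the Michael-acceptor lactone are absent from every earlier step. The forward step must stay acidic throughout.

**22 ⇒ 20.** No skeletal bond is cut; the C4 carboxyl is taken back to the hydroxymethyl group of 20. This turns the acid and the alcohol into a 1,3-diol, the retron for a C–Si and an O–Si bond on one silicon atom. The forward step must oxidise the primary alcohol only and must not epimerise C4 at the aldehyde level. The tert-butyl ester is needed here because either hydroxyl of 20 could otherwise lactonise onto C2.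

**20 ⇒ 19.** The CH2–OH bond and the O–H bond at C5 are traced back to the CH2–Si and O–Si bonds of the oxasilolane 19. The diol is thus stored as a ring whose formation fixes C4. The forward oxidation has to spare an α-substituted acrylate.

**19 ⇒ 18.** The bond from C4 to the future carboxyl carbon is cut, and the PhS group is put back on the C3 methyl carbon with the alkene shifted to C3=C4. In the forward direction this single step makes the ring, one skeletal bond, the C4 stereocentre and the exocyclic methylene. It demands 5-exo attack at C4, delivery from the face of the C5 oxygen, and fragmentation faster than any quenching of the two radicals.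

**18 ⇒ 16 + 17.** The O–Si bond is cut. The tether is hydrolytically labile, so it is attached last, to a free allylic alcohol; 17 supplies the future carboxyl carbon.

**16 ⇒ 15 ⇒ 14 ⇒ 13.** The C–S bond is cut with allylic transposition, after a protecting-group change at the C5 oxygen. This leads back to an adduct with a terminal methylene and an acyloxy group on C4. The trisubstituted alkene then arises with defined geometry in an SN2′ step, and the carbinol configuration in 13 is irrelevant. The forward step must give the isomer with C5 cis to the CH2SPh group, because this geometry blocks lactonisation after desilylation and supplies the allylic strain used in the key step.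

**13 ⇒ 11 + 12.** The C3–C4 bond is cut. 12 brings C2, C3 and the methylene carbon together with the ester that survives to the end. The demand is that the α-silyloxy aldehyde 11 keeps its configuration under amine catalysis.

**11 ⇒ 10 ⇒ 9 ⇒ 8.** These are changes of oxidation level and protecting groups only. The primary benzyl ether of 8 is exchanged for the aldehyde after the secondary hydroxyl has been silylated.

**8 ⇒ 5 + 6 (through 7).** The bond between the chain and the epoxide methylene is cut. 6 supplies C4, C5, the C5 oxygen and the S configuration from the chiral pool. The forward step needs attack at the terminal epoxide carbon only.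

**5 ⇒ 3 ⇒ 1 + 2.** The bond α to the ketone is cut. The eleven carbons of 2 plus the epoxide methylene give twelve of the thirteen chain methylenes, so the ketone must come as a three-carbon unit, which 1 provides after loss of its ester carbon. The forward alkylation must stop at one end of 2.

## Other disconnections considered

**Alternative 1:** The cut is C3–C4 together with a temporary C3–C5 bond. The achiral (Z)-allylic diazoacetate A1 would lose N2 over Rh2(MEPY)4, and the rhodium carbene would add across the Z alkene to give the cyclopropane-fused lactone A2, in which C3, C4 and C5 form the three-membered ring. A later "lactone switch" would open C3–C5 with oxygen on C5 and release the original CH2–O arm as the hydroxymethyl group on C4.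

- In its favour: both stereocentres come from a catalyst and from alkene geometry, with no chiral-pool material and no alcohol protecting groups. A1 should be short to make from 5. The key step belongs to an established reaction class, whereas the key step of the chosen plan is an extrapolation; on this point the alternative is the better.
- Against it here: the cyclopropane has only one acceptor, so opening is not easy. The opening must select C3–C5 over C3–C4 and must end with net retention at C5 (for example halide opening followed by carboxylate displacement) to reach the cis lactone. C3 ends as a methylene, so the exocyclic alkene would have to be added afterwards by enolate chemistry next to the epimerisable C4, and the hydroxymethyl group still needs oxidation.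
- Comparison: on structure both plans tie C4 to a fixed geometric element (ring fusion there, tether here). On mechanism the alternative is safer up to A2 and less safe after it. On step economy it is shorter to the key intermediate and longer after it, so no clear gain overall.

**Alternative 2:** The cut is O1–C5. The linear succinic acid monoester A3, with the free acid at C2, the tert-butyl ester on C4 and C5 as a plain methylene, would be treated with H2O2 and a chiral Mn(pdp)(OTf)2-type catalyst. The bound carboxylate would direct a manganese–oxo species to abstract hydrogen from the γ-methylene, and rebound of the carboxylate oxygen would close the lactone to A4.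

- In its favour: no oxygen at C5 has to be carried or protected, no tin is used, and the route is the shortest of all. On step economy and reagent profile it is better than the chosen plan.
- Against it here: the C5 hydrogens sit next to an ester-bearing carbon and are inductively deactivated towards an electrophilic oxidant, while the chain offers thirteen other methylenes. The cis relation at C5 would have to be imposed by the catalyst against the likely substrate preference for trans. A4 also lacks the methylene, so a base-mediated methylenation on the cis compound would follow.
- Comparison: both plans rest on a key step without direct precedent on the substrate, so they are equal there. Site selectivity and diastereoselectivity are left to catalyst control in the alternative, whereas the tether of the chosen plan can reach only C4 and only from the oxygen face.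

**Alternative 3:** The cuts are C2–C3 and C2–O1, with the carbonyl carbon coming from CO. The syn homopropargylic alcohol A5, carrying a silyloxymethyl group on C4, would react with CO over PdCl2, PPh3 and SnCl2. An alkoxycarbonyl–palladium species formed at the hydroxyl would add across the alkyne and give the α-methylene lactone A6 directly.

- In its favour: the complete methylene lactone forms in one catalytic step, late, from a robust open-chain precursor. The methylene arises without a methylenation reagent, which equals the chosen plan. The assembly of A5 from a chain aldehyde and a four-carbon propargyl unit is convergent, which is better than the linear chosen route.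
- Against it here: silyl removal and oxidation of the hydroxymethyl group to the acid would have to be done on the finished methylene lactone. At the aldehyde stage the C4 hydrogen is activated by both carbonyl groups and the ring favours the trans isomer. The syn relation in A5 needs a stoichiometric chiral allenylmetal reagent of matched configuration, and CO under pressure is required.
- Comparison: the oxidation problem at the carboxyl carbon is shared (step 14 of the chosen plan), but there it is met on an open-chain tert-butyl ester without a ring driving force towards trans. The number of steps after the key step is two against three, a slight advantage for the alternative. The chosen plan derives C4 from C5 intramolecularly, while the alternative relies on reagent control.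

Key step: step 12

Remark on the chemistry: the labels O1 and C2 to C5 always mean the lactone atoms of 25, also in open-chain compounds whose systematic names use other locants. The descriptors of 6 (S), 18 (4S in chain numbering), 19 (4S,5S) and 25 (2S,3S in oxolane numbering) were checked against one another and describe one spatial series, so no structure needed correction. The trans oxasilolane does correspond to the cis lactone.

## Route

Step 1
Reactants: 1 tert-butyl acetoacetate; 2 1,11-dibromoundecane
Product: 3 tert-butyl 2-acetyl-13-bromotridecanoate (racemic at C2, of no consequence)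
Conditions: K2CO3, DMF, 50 °C; 2 in threefold excess (recovered)
Reagents that add atoms: none
Why: Acetoacetic ester alkylation at carbon by a primary bromide; the excess of 2 suppresses reaction at both chain ends, and the monoalkylated β-keto ester is less acidic and more hindered, so a second C-alkylation is minor.

Step 2
Reactants: 3
Product: 5 2-(12-bromododecyl)-2-methyl-1,3-dioxolane, via 14-bromotetradecan-2-one 4 (not isolated)
Conditions: TsOH·H2O (cat.), PhMe, reflux; then HOCH2CH2OH, Dean–Stark, reflux
Reagents that add atoms: ethylene glycol, OCCO
Why: Acid-induced loss of isobutene from the tert-butyl β-keto ester and decarboxylation of the β-keto acid (ketonic cleavage of the acetoacetic ester synthesis) give the methyl ketone, which is ketalised in the same flask with azeotropic removal of water; the glycol is added only after gas evolution ends so that the β-keto ester is not ketalised first.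

Step 3
Reactants: 5; 6 (S)-benzyl glycidyl ether
Product: 8 (2S)-1-(benzyloxy)-15-(2-methyl-1,3-dioxolan-2-yl)pentadecan-2-ol, via Grignard reagent 7 (not isolated)
Conditions: Mg, THF, 45 °C; then CuI (10 mol%), 6, THF, −30 → 0 °C
Reagents that add atoms: none
Why: Copper-catalysed Grignard opening of a terminal epoxide at its unsubstituted carbon; the stereocentre of 6 is not involved and becomes C5 with S configuration, and the chain now has its thirteen methylenes.

Step 4
Reactants: 8
Product: 9 (2S)-1-(benzyloxy)-2-[(tert-butyldimethylsilyl)oxy]-15-(2-methyl-1,3-dioxolan-2-yl)pentadecane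
Conditions: TBSCl, imidazole, DMF, rt
Reagents that add atoms: tert-butyldimethylsilyl chloride, CC(C)(C)[Si](C)(C)Cl
Why: Standard silylation of a secondary alcohol; the TBS ether is chosen because it has to last through hydrogenolysis, oxidation, an amine-mediated coupling and a thiolate substitution.

Step 5
Reactants: 9
Product: 10 (2S)-2-[(tert-butyldimethylsilyl)oxy]-15-(2-methyl-1,3-dioxolan-2-yl)pentadecan-1-ol
Conditions: H2 (1 atm), 10% Pd/C, EtOAc, rt
Reagents that add atoms: none
Why: Hydrogenolysis of a benzyl ether under neutral conditions; silyl ether and dioxolane are inert, and the absence of base avoids silyl migration to the primary oxygen.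

Step 6
Reactants: 10
Product: 11 (2S)-2-[(tert-butyldimethylsilyl)oxy]-15-(2-methyl-1,3-dioxolan-2-yl)pentadecanal
Conditions: TEMPO (10 mol%), PhI(OAc)2, CH2Cl2, rt
Reagents that add atoms: none
Why: Oxoammonium-mediated oxidation stops at the aldehyde in the absence of water and involves no base, so the α-silyloxy stereocentre should be preserved; 11 is used at once.

Step 7
Reactants: 11; 12 tert-butyl acrylate
Product: 13 tert-butyl (4S)-4-[(tert-butyldimethylsilyl)oxy]-3-hydroxy-2-methylidene-17-(2-methyl-1,3-dioxolan-2-yl)heptadecanoate (both C3 epimers)
Conditions: quinuclidine (0.5 equiv), MeOH (2 equiv), 12 (5 equiv, neat), rt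
Reagents that add atoms: none
Why: Morita–Baylis–Hillman reaction; the α-oxygenated aldehyde is an activated electrophile and the protic additive speeds the proton-transfer step that limits the rate with a hindered acrylate; the new carbinol centre (future C4) needs no control because step 9 removes it.

Step 8
Reactants: 13
Product: 14 tert-butyl (4S)-3-(acetyloxy)-4-[(tert-butyldimethylsilyl)oxy]-2-methylidene-17-(2-methyl-1,3-dioxolan-2-yl)heptadecanoate (both C3 epimers)
Conditions: Ac2O, Et3N, DMAP (cat.), CH2Cl2, 0 °C
Reagents that add atoms: acetic anhydride, CC(=O)OC(C)=O
Why: Routine acetylation that turns the allylic hydroxyl into a leaving group for the allylic substitution.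

Step 9
Reactants: 14
Product: 15 tert-butyl (2Z,4S)-4-[(tert-butyldimethylsilyl)oxy]-17-(2-methyl-1,3-dioxolan-2-yl)-2-[(phenylsulfanyl)methyl]heptadec-2-enoate
Conditions: PhSH, Et3N, THF, 0 °C → rt
Reagents that add atoms: thiophenol, Sc1ccccc1
Why: SN2′ substitution of a Morita–Baylis–Hillman acetate by thiolate (conjugate addition, then loss of acetate); the trisubstituted alkene should form with the branched C5 carbon trans to the ester, which is Z by the sequence rules because CH2S outranks the ester carbon, and this is the thermodynamically preferred isomer.

Step 10
Reactants: 15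
Product: 16 tert-butyl (2Z,4S)-4-hydroxy-17-(2-methyl-1,3-dioxolan-2-yl)-2-[(phenylsulfanyl)methyl]heptadec-2-enoate
Conditions: HF·pyridine, pyridine, THF, 0 °C → rt
Reagents that add atoms: none
Why: Buffered fluoride cleavage of the silyl ether without basic alkoxide, so sulfide, dioxolane and tert-butyl ester stay; the freed hydroxyl cannot lactonise because the ester lies trans to C5 across the alkene.

Step 11
Reactants: 16; 17 (bromomethyl)chlorodimethylsilane
Product: 18 tert-butyl (2Z,4S)-4-{[(bromomethyl)dimethylsilyl]oxy}-17-(2-methyl-1,3-dioxolan-2-yl)-2-[(phenylsulfanyl)methyl]heptadec-2-enoate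
Conditions: Et3N, DMAP (cat.), CH2Cl2, 0 °C; rapid filtration through Et3N-deactivated silica
Reagents that add atoms: none
Why: Silylation of a secondary alcohol by a reactive chlorosilane; the hydrolytically labile tether is attached immediately before the radical step and 18 is not stored.

Step 12
Reactants: 18
Product: 19 tert-butyl 2-[(4S,5S)-2,2-dimethyl-5-[13-(2-methyl-1,3-dioxolan-2-yl)tridecyl]-1,2-oxasilolan-4-yl]prop-2-enoate
Conditions: (Bu3Sn)2 (1.1 equiv), PhH (0.01 M), hν (sunlamp), reflux
Reagents that add atoms: none
Why: Proposed new method: photolysis of (Bu3Sn)2 supplies Bu3Sn radicals that abstract bromine from the Si–CH2Br group; the nucleophilic α-silyl radical adds to the electron-poor β-carbon C4 of the enoate, the tertiary α-ester radical at C3 expels PhS radical by β-scission to leave C3=CH2, and PhS radical is taken up by the distannane to return Bu3Sn radical, so no hydrogen donor is present that could reduce either carbon radical. The closest known reaction types are the radical cyclisation of (bromomethyl)dimethylsilyl ethers of allylic alcohols and the radical allylation by addition–fragmentation of allylic sulfides (Keck allylation type); their combination on a 2-(arylthiomethyl)alk-2-enoate has not been demonstrated. The one ring formed, the 1,2-oxasilolane, closes in the 5-exo-trig mode; the 6-endo mode would mean attack at the fully substituted C3 and an unstabilised radical at C4, so sterics, polarity and radical stability all point to C4. The new stereocentre C4 is controlled by C5: allylic 1,3-strain with the cis CH2SPh group holds the C5–H bond in the alkene plane, so the tether oxygen lies on one face and the chain on the other, and delivery from the oxygen face through a chair-like transition state with the chain pseudo-equatorial should give the trans-4,5-disubstituted oxasilolane, which is the arrangement that becomes the cis lactone. The step also needs bromine abstraction in preference to attack of tin on the sulfide or the alkene, which the weak C–Br bond beside silicon secures, and high dilution keeps ring closure ahead of intermolecular addition to the acrylate of the product.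

Step 13
Reactants: 19
Product: 20 tert-butyl (3R,4S)-4-hydroxy-3-(hydroxymethyl)-2-methylidene-17-(2-methyl-1,3-dioxolan-2-yl)heptadecanoate
Conditions: KF, KHCO3, 30% H2O2, THF/MeOH (1:1), rt
Reagents that add atoms: hydrogen peroxide, OO
Why: Tamao oxidation of a cyclic alkoxysilane converts C–Si into C–OH at a primary carbon and frees the C5 hydroxyl; the tert-butyl ester resists attack by either hydroxyl, and an α-branched acrylic ester is a poor acceptor for hydroperoxide under these mild conditions.

Step 14
Reactants: 20
Product: 22 4-tert-butyl hydrogen (2S)-2-[(1S)-1-hydroxy-14-(2-methyl-1,3-dioxolan-2-yl)tetradecyl]-3-methylidenebutanedioate, via hydroxy aldehyde 21 (not isolated)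
Conditions: TEMPO (20 mol%), PhI(OAc)2 (2.5 equiv), MeCN/H2O (1:1), 0 °C → rt
Reagents that add atoms: water, O
Why: Oxoammonium oxidation is selective for the primary alcohol and carries the aldehyde hydrate on to the acid while the secondary hydroxyl is left; the medium is weakly acidic, which protects C4 and the exocyclic alkene, and any partial loss of the dioxolane here is harmless.

Step 15
Reactants: 22
Product: 25 allo-pertusaric acid [(2S,3S)-4-methylidene-5-oxo-2-(14-oxopentadecyl)oxolane-3-carboxylic acid], via hydroxy diacid 23 (not isolated), via ketal lactone acid 24 (not isolated)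
Conditions: TFA/CH2Cl2 (1:2), 0 °C → rt; then H2O, rt
Reagents that add atoms: water, O
Why: Acidolysis of the tert-butyl ester, acid-catalysed lactonisation of the γ-hydroxy acid (the C5 hydroxyl can form only the five-membered ring onto C2) and hydrolysis of the dioxolane all run under one acidic regime; no base is used, so C4 and the exocyclic methylene are not put at risk.

## Compound list

1 | tert-butyl acetoacetate | CC(=O)CC(=O)OC(C)(C)C | starting material
2 | 1,11-dibromoundecane | BrCCCCCCCCCCCBr | starting material
3 | tert-butyl 2-acetyl-13-bromotridecanoate (racemic) | CC(=O)C(CCCCCCCCCCCBr)C(=O)OC(C)(C)C | intermediate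
4 | 14-bromotetradecan-2-one | CC(=O)CCCCCCCCCCCCBr | intermediate (not isolated)
5 | 2-(12-bromododecyl)-2-methyl-1,3-dioxolane | CC1(CCCCCCCCCCCCBr)OCCO1 | intermediate
6 | (S)-benzyl glycidyl ether | c1ccccc1COC[C@@H]1CO1 | starting material
7 | [12-(2-methyl-1,3-dioxolan-2-yl)dodecyl]magnesium bromide | CC1(CCCCCCCCCCCC[Mg]Br)OCCO1 | intermediate (not isolated)
8 | (2S)-1-(benzyloxy)-15-(2-methyl-1,3-dioxolan-2-yl)pentadecan-2-ol | c1ccccc1COC[C@@H](O)CCCCCCCCCCCCCC1(C)OCCO1 | intermediate
9 | (2S)-1-(benzyloxy)-2-[(tert-butyldimethylsilyl)oxy]-15-(2-methyl-1,3-dioxolan-2-yl)pentadecane | c1ccccc1COC[C@@H](O[Si](C)(C)C(C)(C)C)CCCCCCCCCCCCCC1(C)OCCO1 | intermediate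
10 | (2S)-2-[(tert-butyldimethylsilyl)oxy]-15-(2-methyl-1,3-dioxolan-2-yl)pentadecan-1-ol | OC[C@@H](O[Si](C)(C)C(C)(C)C)CCCCCCCCCCCCCC1(C)OCCO1 | intermediate
11 | (2S)-2-[(tert-butyldimethylsilyl)oxy]-15-(2-methyl-1,3-dioxolan-2-yl)pentadecanal | O=C[C@@H](O[Si](C)(C)C(C)(C)C)CCCCCCCCCCCCCC1(C)OCCO1 | intermediate
12 | tert-butyl acrylate | C=CC(=O)OC(C)(C)C | starting material
13 | tert-butyl (4S)-4-[(tert-butyldimethylsilyl)oxy]-3-hydroxy-2-methylidene-17-(2-methyl-1,3-dioxolan-2-yl)heptadecanoate (both C3 epimers) | C=C(C(=O)OC(C)(C)C)C(O)[C@@H](O[Si](C)(C)C(C)(C)C)CCCCCCCCCCCCCC1(C)OCCO1 | intermediate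
14 | tert-butyl (4S)-3-(acetyloxy)-4-[(tert-butyldimethylsilyl)oxy]-2-methylidene-17-(2-methyl-1,3-dioxolan-2-yl)heptadecanoate (both C3 epimers) | C=C(C(=O)OC(C)(C)C)C(OC(C)=O)[C@@H](O[Si](C)(C)C(C)(C)C)CCCCCCCCCCCCCC1(C)OCCO1 | intermediate
15 | tert-butyl (2Z,4S)-4-[(tert-butyldimethylsilyl)oxy]-17-(2-methyl-1,3-dioxolan-2-yl)-2-[(phenylsulfanyl)methyl]heptadec-2-enoate | CC(C)(C)OC(=O)/C(CSc1ccccc1)=C/[C@@H](O[Si](C)(C)C(C)(C)C)CCCCCCCCCCCCCC1(C)OCCO1 | intermediate
16 | tert-butyl (2Z,4S)-4-hydroxy-17-(2-methyl-1,3-dioxolan-2-yl)-2-[(phenylsulfanyl)methyl]heptadec-2-enoate | CC(C)(C)OC(=O)/C(CSc1ccccc1)=C/[C@@H](O)CCCCCCCCCCCCCC1(C)OCCO1 | intermediate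
17 | (bromomethyl)chlorodimethylsilane | C[Si](C)(Cl)CBr | starting material
18 | tert-butyl (2Z,4S)-4-{[(bromomethyl)dimethylsilyl]oxy}-17-(2-methyl-1,3-dioxolan-2-yl)-2-[(phenylsulfanyl)methyl]heptadec-2-enoate | CC(C)(C)OC(=O)/C(CSc1ccccc1)=C/[C@@H](O[Si](C)(C)CBr)CCCCCCCCCCCCCC1(C)OCCO1 | intermediate
19 | tert-butyl 2-[(4S,5S)-2,2-dimethyl-5-[13-(2-methyl-1,3-dioxolan-2-yl)tridecyl]-1,2-oxasilolan-4-yl]prop-2-enoate | CC(C)(C)OC(=O)C(=C)[C@@H]1C[Si](C)(C)O[C@H]1CCCCCCCCCCCCCC2(C)OCCO2 | intermediate
20 | tert-butyl (3R,4S)-4-hydroxy-3-(hydroxymethyl)-2-methylidene-17-(2-methyl-1,3-dioxolan-2-yl)heptadecanoate | CC(C)(C)OC(=O)C(=C)[C@H](CO)[C@@H](O)CCCCCCCCCCCCCC1(C)OCCO1 | intermediate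
21 | tert-butyl (3S,4S)-3-formyl-4-hydroxy-2-methylidene-17-(2-methyl-1,3-dioxolan-2-yl)heptadecanoate | CC(C)(C)OC(=O)C(=C)[C@H](C=O)[C@@H](O)CCCCCCCCCCCCCC1(C)OCCO1 | intermediate (not isolated)
22 | 4-tert-butyl hydrogen (2S)-2-[(1S)-1-hydroxy-14-(2-methyl-1,3-dioxolan-2-yl)tetradecyl]-3-methylidenebutanedioate | CC(C)(C)OC(=O)C(=C)[C@H](C(=O)O)[C@@H](O)CCCCCCCCCCCCCC1(C)OCCO1 | intermediate
23 | (2S)-2-[(1S)-1-hydroxy-14-(2-methyl-1,3-dioxolan-2-yl)tetradecyl]-3-methylidenebutanedioic acid | OC(=O)C(=C)[C@H](C(=O)O)[C@@H](O)CCCCCCCCCCCCCC1(C)OCCO1 | intermediate (not isolated)
24 | (2S,3S)-4-methylidene-2-[13-(2-methyl-1,3-dioxolan-2-yl)tridecyl]-5-oxooxolane-3-carboxylic acid | C=C1C(=O)O[C@@H](CCCCCCCCCCCCCC2(C)OCCO2)[C@H]1C(=O)O | intermediate (not isolated)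
25 | allo-pertusaric acid, (2S,3S)-4-methylidene-5-oxo-2-(14-oxopentadecyl)oxolane-3-carboxylic acid | C=C1C(=O)O[C@@H](CCCCCCCCCCCCCC(C)=O)[C@H]1C(=O)O | target

## Step count and least certain steps

Total: 15 steps. Longest linear sequence: 15 steps (1 and 2 to 25); 6, 12 and 17 enter as purchased reagents.

**Step 12 (key step).** Three processes are the likely failures: loss of the labile tether before the radical is formed; a fragmentation that lags behind so that thiyl radical re-adds to the enoate of 18 or to the acrylate of 19 and starts isomerisation or oligomerisation; and delivery to the wrong face if the allylic-strain control is weaker than assumed. A change of conditions only would be Bu3SnH with AIBN by syringe pump, but that introduces hydrogen donors and is not the fallback.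

The fallback separates ring closure from methylene formation and uses known reaction types only. It sets out from 11 and returns at 19.
- Wittig reaction of 11 with tert-butyl (triphenylphosphoranylidene)acetate would give the (E)-enoate F1.
- HF·pyridine would free the alcohol F2, and 17 with Et3N would give the (bromomethyl)silyl ether F3.
- Bu3SnH and AIBN in refluxing benzene, the established tethered cyclisation onto the β-carbon of an enoate, would give the saturated oxasilolane ester F4. Here the trans preference rests on the chair-like transition state alone, so a separation of diastereomers may be needed.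
- Deprotonation with LiN(iPr)2 at −78 °C and trapping with dimethylmethylideneammonium iodide (Eschenmoser's salt) would give the Mannich base F5.
- Methylation with MeI to the ammonium iodide F6 and elimination with DBU would then deliver 19.

**Step 7.** The coupling may be slow with the hindered acrylate. During a long exposure to the amine the α-silyloxy aldehyde may enolise, which would erode the configuration at C5, or the silyl group may migrate. The fallback sets out from 11 and returns at 13. Hydroalumination of tert-butyl propiolate with iBu2AlH and N-methylmorpholine N-oxide in THF at 0 °C would give the α-aluminated acrylate F7, which adds to 11 within a short time under non-basic conditions to give 13 directly.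

**Step 9.** The substitution may take the wrong regiochemical course (attack at the carbinol carbon without transposition) or give a mixture of alkene isomers, and the hindered environment next to the silyloxy group may slow the elimination. The fallback sets out from 13 and returns at 15. Treatment of 13 with NBS and Me2S in CH2Cl2 would give the rearranged (Z)-allylic bromide F8, which PhSNa would convert by direct SN2 displacement into 15.

**Step 14.** Epimerisation at C4 may occur at the aldehyde stage, since that hydrogen is activated by the formyl group and by the conjugated alkene. Retro-aldol cleavage or over-oxidation of the secondary alcohol are further risks. The fallback lactonises before oxidising; it sets out from 20 and returns at 25.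
- Selective silylation of the primary hydroxyl with TBDPSCl and imidazole would give the silyl ether F9.
- TFA in wet CH2Cl2 would cleave the ester and the dioxolane and close the only possible lactone to the silyloxymethyl lactone F10.
- HF·pyridine would free the hydroxymethyl lactone F11.
- Jones oxidation (CrO3, H2SO4, acetone, 0 °C) would give 25 under strongly acidic conditions, in which enolisation at C4 is slow relative to oxidation of the aldehyde hydrate.

## Further compounds

F1 | step 12 | tert-butyl (2E,4S)-4-[(tert-butyldimethylsilyl)oxy]-17-(2-methyl-1,3-dioxolan-2-yl)heptadec-2-enoate | CC(C)(C)OC(=O)/C=C/[C@@H](O[Si](C)(C)C(C)(C)C)CCCCCCCCCCCCCC1(C)OCCO1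
F2 | step 12 | tert-butyl (2E,4S)-4-hydroxy-17-(2-methyl-1,3-dioxolan-2-yl)heptadec-2-enoate | CC(C)(C)OC(=O)/C=C/[C@@H](O)CCCCCCCCCCCCCC1(C)OCCO1
F3 | step 12 | tert-butyl (2E,4S)-4-{[(bromomethyl)dimethylsilyl]oxy}-17-(2-methyl-1,3-dioxolan-2-yl)heptadec-2-enoate | CC(C)(C)OC(=O)/C=C/[C@@H](O[Si](C)(C)CBr)CCCCCCCCCCCCCC1(C)OCCO1
F4 | step 12 | tert-butyl 2-[(4S,5S)-2,2-dimethyl-5-[13-(2-methyl-1,3-dioxolan-2-yl)tridecyl]-1,2-oxasilolan-4-yl]acetate | CC(C)(C)OC(=O)C[C@@H]1C[Si](C)(C)O[C@H]1CCCCCCCCCCCCCC2(C)OCCO2
F5 | step 12 | tert-butyl 3-(dimethylamino)-2-[(4S,5S)-2,2-dimethyl-5-[13-(2-methyl-1,3-dioxolan-2-yl)tridecyl]-1,2-oxasilolan-4-yl]propanoate (both C2 epimers) | CC(C)(C)OC(=O)C(CN(C)C)[C@@H]1C[Si](C)(C)O[C@H]1CCCCCCCCCCCCCC2(C)OCCO2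
F6 | step 12 | trimethylammonium iodide obtained from F5 by N-methylation | CC(C)(C)OC(=O)C(C[N+](C)(C)C)[C@@H]1C[Si](C)(C)O[C@H]1CCCCCCCCCCCCCC2(C)OCCO2.[I-]
F7 | step 7 | [1-(tert-butoxycarbonyl)ethenyl]bis(2-methylpropyl)aluminium | C=C(C(=O)OC(C)(C)C)[Al](CC(C)C)CC(C)C
F8 | step 9 | tert-butyl (2Z,4S)-2-(bromomethyl)-4-[(tert-butyldimethylsilyl)oxy]-17-(2-methyl-1,3-dioxolan-2-yl)heptadec-2-enoate | CC(C)(C)OC(=O)/C(CBr)=C/[C@@H](O[Si](C)(C)C(C)(C)C)CCCCCCCCCCCCCC1(C)OCCO1
F9 | step 14 | tert-butyl (3R,4S)-3-{[(tert-butyldiphenylsilyl)oxy]methyl}-4-hydroxy-2-methylidene-17-(2-methyl-1,3-dioxolan-2-yl)heptadecanoate | CC(C)(C)OC(=O)C(=C)[C@H](CO[Si](c1ccccc1)(c1ccccc1)C(C)(C)C)[C@@H](O)CCCCCCCCCCCCCC1(C)OCCO1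
F10 | step 14 | (4R,5S)-4-{[(tert-butyldiphenylsilyl)oxy]methyl}-3-methylidene-5-(14-oxopentadecyl)oxolan-2-one | C=C1C(=O)O[C@@H](CCCCCCCCCCCCCC(C)=O)[C@H]1CO[Si](c1ccccc1)(c1ccccc1)C(C)(C)C
F11 | step 14 | (4R,5S)-4-(hydroxymethyl)-3-methylidene-5-(14-oxopentadecyl)oxolan-2-one | C=C1C(=O)O[C@@H](CCCCCCCCCCCCCC(C)=O)[C@H]1CO
A1 | alternative 1 | (2Z)-16-(2-methyl-1,3-dioxolan-2-yl)hexadec-2-en-1-yl diazoacetate | [N-]=[N+]=CC(=O)OC/C=C\CCCCCCCCCCCCCC1(C)OCCO1
A2 | alternative 1 | all-cis 6-[13-(2-methyl-1,3-dioxolan-2-yl)tridecyl]-3-oxabicyclo[3.1.0]hexan-2-one | O=C1OC[C@H]2[C@@H]1[C@H]2CCCCCCCCCCCCCC3(C)OCCO3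
A3 | alternative 2 | 3-(tert-butoxycarbonyl)-18-oxononadecanoic acid (single enantiomer as drawn) | OC(=O)C[C@H](C(=O)OC(C)(C)C)CCCCCCCCCCCCCCC(C)=O
A4 | alternative 2 | tert-butyl cis-5-oxo-2-(14-oxopentadecyl)oxolane-3-carboxylate | O=C1C[C@H](C(=O)OC(C)(C)C)[C@H](CCCCCCCCCCCCCC(C)=O)O1
A5 | alternative 3 | syn 3-{[(tert-butyldimethylsilyl)oxy]methyl}-17-(2-methyl-1,3-dioxolan-2-yl)heptadec-1-yn-4-ol | C#C[C@H](CO[Si](C)(C)C(C)(C)C)[C@@H](O)CCCCCCCCCCCCCC1(C)OCCO1
A6 | alternative 3 | cis 4-{[(tert-butyldimethylsilyl)oxy]methyl}-3-methylidene-5-[13-(2-methyl-1,3-dioxolan-2-yl)tridecyl]oxolan-2-one | C=C1C(=O)O[C@@H](CCCCCCCCCCCCCC2(C)OCCO2)[C@H]1CO[Si](C)(C)C(C)(C)C
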